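**Retrosynthetic overview**
- The target is unmasked last, by double O-demethylation of its bis(methyl ether).
- Key disconnection: the diaryl ether C–O bond on the ring B side (ring B = dibromo ring, ring A = monobromo ring), at the carbon flanked by OMe and Br. The target has no inter-ring C–C bond, so this is the only strategic bond.
- Ring B acts as an aryl cation equivalent (an aryl(2,4,6-trimethoxyphenyl)iodonium salt of trivalent iodine) and ring A as the phenolate of commercial 5-bromo-2-methoxyphenol, so two innately nucleophilic centres are joined by polarity reversal.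
- The iodonium salt comes from the aryl iodide made by directed ortho-lithiation and iodination of 3,4-dibromoanisole; the same carbon is first a carbanion, then a cation equivalent.
- No ring is built: both benzene rings are bought intact; ring B is functionalised first and then joined to ring A.

Assumption: the target has no stereocentre and no hindered axis (the diaryl ether rotates freely), so it is achiral and needs no enantiocontrol.

**Step 1**
Reactants: 1 1,2-dibromo-4-methoxybenzene (3,4-dibromoanisole)
Product: 3 1,2-dibromo-3-iodo-4-methoxybenzene, via (2,3-dibromo-6-methoxyphenyl)lithium 2 (not isolated)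
Conditions: LiN(i-Pr)2 (1.1 equiv), THF, –78 °C, 1 h; then I2 (1.2 equiv), THF, –78 °C to rt
Reagents that add atoms: iodine, II
Why: Directed ortho-metalation followed by iodinolysis: the C–H between OMe and Br is the most acidic site of 1, the aryllithium formed there is already the most stabilised anion (so halogen dance has no driving force, and LiBr loss is slow at –78 °C), and iodine traps it to give 3 with no stereocentre involved.

**Step 2**
Reactants: 3 1,2-dibromo-3-iodo-4-methoxybenzene; 4 1,3,5-trimethoxybenzene; 5 5-bromo-2-methoxyphenol
Product: 9 1,2-dibromo-3-(5-bromo-2-methoxyphenoxy)-4-methoxybenzene, via Koser-type hydroxy(tosyloxy)iodoarene 6 (not isolated), via aryl(2,4,6-trimethoxyphenyl)iodonium tosylate 7 (not isolated), via potassium 5-bromo-2-methoxyphenolate 8 (not isolated)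
Conditions: 3 (1.15 equiv), mCPBA (1.1 equiv), TsOH·H2O (1.1 equiv), MeCN, 55 °C, 1 h; then 4 (1.1 equiv), 55 °C to rt, 30 min; evaporate, toluene azeotrope; then add to 5 (1.0 equiv) + KOt-Bu (2.3 equiv), THF, 0 to 50 °C, 4 h
Reagents that add atoms: none
Why: One-pot polarity reversal and metal-free O-arylation: peracid oxidation of the aryl iodide to a Koser-type trivalent-iodine species and electrophilic aromatic substitution on 1,3,5-trimethoxybenzene give the diaryliodonium salt, and ligand coupling of the phenolate at trivalent iodine transfers the less electron-rich, di-ortho-substituted dibromoanisyl group (the trimethoxyphenyl group is a non-transferring dummy, neither aryl has an ortho hydrogen for an aryne pathway, and the slight excess of 3 leaves no peracid to oxidise the phenolate), forming the hindered ether without touching any C–Br bond and creating no stereocentre.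

**Step 3**
Reactants: 9 1,2-dibromo-3-(5-bromo-2-methoxyphenoxy)-4-methoxybenzene
Product: 11 3,4-dibromo-2-(5-bromo-2-hydroxyphenoxy)phenol, via bis(dibromoboryl) ether 10 (not isolated)
Conditions: BBr3 (5 equiv), CH2Cl2, –78 °C to rt, 12 h; then ice-water
Reagents that add atoms: none
Why: Lewis-acid ether cleavage (BBr3 demethylation): boron coordinates each methoxy oxygen, bromide removes the methyl group by SN2 as bromomethane, the aryloxyboranes are hydrolysed on work-up, and the aryl C–Br bonds and the diaryl ether linkage (no SN2-capable carbon) are inert, so the achiral target is released directly.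

**Compound list**
1 | 1,2-dibromo-4-methoxybenzene (3,4-dibromoanisole) | COc1ccc(Br)c(Br)c1 | starting material
2 | (2,3-dibromo-6-methoxyphenyl)lithium | [Li]c1c(OC)ccc(Br)c1Br | intermediate
3 | 1,2-dibromo-3-iodo-4-methoxybenzene | COc1ccc(Br)c(Br)c1I | intermediate
4 | 1,3,5-trimethoxybenzene | COc1cc(OC)cc(OC)c1 | starting material
5 | 5-bromo-2-methoxyphenol | COc1ccc(Br)cc1O | starting material
6 | 1,2-dibromo-3-[hydroxy(tosyloxy)-λ3-iodanyl]-4-methoxybenzene | COc1ccc(Br)c(Br)c1I(O)OS(=O)(=O)c1ccc(C)cc1 | intermediate
7 | (2,3-dibromo-6-methoxyphenyl)(2,4,6-trimethoxyphenyl)iodonium 4-methylbenzenesulfonate | COc1ccc(Br)c(Br)c1[I+]c1c(OC)cc(OC)cc1OC.Cc1ccc(cc1)S(=O)(=O)[O-] | intermediate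
8 | potassium 5-bromo-2-methoxyphenolate | COc1ccc(Br)cc1[O-].[K+] | intermediate
9 | 1,2-dibromo-3-(5-bromo-2-methoxyphenoxy)-4-methoxybenzene | COc1ccc(Br)cc1Oc1c(OC)ccc(Br)c1Br | intermediate
10 | 1,2-dibromo-3-[5-bromo-2-(dibromoboryloxy)phenoxy]-4-(dibromoboryloxy)benzene | BrB(Br)Oc1ccc(Br)cc1Oc1c(OB(Br)Br)ccc(Br)c1Br | intermediate
11 | 3,4-dibromo-2-(5-bromo-2-hydroxyphenoxy)phenol | Oc1ccc(Br)cc1Oc1c(O)ccc(Br)c1Br | target

**Totals**
Total step count: 3. Longest linear sequence: 3 (1 → 3 → 9 → 11).

**Steps most likely to fail, with fallbacks**

Step 2 is the highest risk. The hindered iodide may oxidise slowly, m-chlorobenzoate or residual water may interfere in the one-pot sequence, and aryl transfer to the phenolate may be sluggish. The fallback sets out from 3 and couples it directly with 5 by a copper-catalysed Ullmann ether synthesis (CuI 10 mol %, picolinic acid 20 mol %, K3PO4, DMSO, 90 °C). The C–I bond of 3 reacts well before any C–Br bond. This normal-polarity cross-coupling comes back to the route at 9 and makes no new compound (F0).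

Step 1 is the next risk. Aryllithium 2 carries an ortho bromine and can lose LiBr to an aryne or scramble halogens if it warms or accumulates. The fallback sets out from 1 and never lets the anion build up: LiN(i-Pr)2 is added to a –78 °C THF solution of 1 and Me3SiCl (in situ quench) to give (2,3-dibromo-6-methoxyphenyl)trimethylsilane F1. Ipso-iododesilylation of this silane (ICl, CH2Cl2, 0 °C) then comes back to the route at 3.

Step 3 is the least risky. The ring B methoxy group is hindered and may cleave incompletely, and the HBr formed could promote bromine migration on the electron-rich bromophenol rings. The fallback sets out from 9 and replaces the boron Lewis acid by silyl-transfer dealkylation with Me3SiI (CHCl3, 60 °C). This gives 1,2-dibromo-3-[5-bromo-2-(trimethylsilyloxy)phenoxy]-4-(trimethylsilyloxy)benzene F2, in which the phenols stay masked. Neutral methanolysis (MeOH, rt) then comes back to the route at 11.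

**Further compounds**
F1 | step 1 | (2,3-dibromo-6-methoxyphenyl)trimethylsilane | COc1ccc(Br)c(Br)c1[Si](C)(C)C
F0 | step 2 | none | none
F2 | step 3 | 1,2-dibromo-3-[5-bromo-2-(trimethylsilyloxy)phenoxy]-4-(trimethylsilyloxy)benzene | C[Si](C)(C)Oc1ccc(Br)cc1Oc1c(O[Si](C)(C)C)ccc(Br)c1Br
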